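If your hunch holds that less free catalyst means proportionally less target, the flask at 1 mol% should end near 4.50 % of the solid substrate charged, but the earlier runs speak against it, because theta at 1.4 mol% and epsilon at 2.2 mol% both finish alike.

the same everywhere: solid substrate 0.020 M
- theta: coupling partner 4 equiv; free catalyst 1.4 mol%; run made earlier
- epsilon: coupling partner 4 equiv; free catalyst 2.2 mol%; run made earlier
- flask: coupling partner 4.00 equiv; free catalyst 1 mol%; time 6.0 d

| run | time / d | target / % |
|---|---|---|
| theta | 0.250 | 0 |
| theta | 0.500 | 1.2 |
| theta | 0.833 | 2.1 |
| theta | 1.25 | 3.4 |
| theta | 2.00 | 6.3 |
| theta | 4.00 | 9.8 |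
| epsilon | 0.250 | 0.7 |
| epsilon | 0.625 | 1.7 |
| epsilon | 1.25 | 4.9 |
| epsilon | 2.08 | 8.0 |
| epsilon | 3.00 | 9.1 |
| epsilon | 4.00 | 9.9 |

(readings scatter by 0.5 percentage points)

- dusk: doubling the amount of free catalyst, all else as stated
- noon: doubling the amount of coupling partner, all else as stated
- summer: doubling the dissolution coefficient of the solid substrate, all else as stated
- spring: doubling the solubility of the solid substrate, all else as stated

- solid, in amounts per volume of the solution: solid substrate
- the analysis behind the earlier runs scatters by 0.5 percentage points, standard deviation
- reactions considered so far: catalyst intermediate C -> free catalyst + target; coupling partner + target -> over-reaction product; solid substrate <-> starting material; catalyst intermediate A <-> catalyst intermediate B; coupling partner + free catalyst -> catalyst intermediate A; starting material + catalyst intermediate B -> catalyst intermediate C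
- at the start none of the solid substrate is in solution

- amount of target at 6.0 d, in percent of the solid substrate charged
- the change that raises the amount of target at 6.0 d, in percent of the solid substrate charged most ("none" if none brings more than 2 percentage points) (dusk / noon / summer / spring / none)
- amount of target at 6.0 d, in percent of the solid substrate charged, after summer

I would ask for the end state first. Coupling partner stands in excess, so you can treat the loss of target to over-reaction product as pseudo-first-order, and target then climbs towards a level equal to its feed times a fixed time. Epsilon shows the bend best, so I read that time there, taking its last reading as the level and asking how far its reading at 2.08 d has closed the gap to it: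

fixed time = 2.08 d / ln(9.9 % / (9.9 % − 8.0 %)) = 1.26 d

That time is the holding time, and it is a reading with the scatter of its readings, which weighs heavily on so small a gap. It is shorter than the 6.0 d you ask about, so the flask should stand close to its level:

share of level reached = 1 − exp(−6.0 d / 1.26 d) = 99.1 %

With epsilon's level kept, I get 9.82 %. The forecast says 9 %, names spring as the best change and gives 12 % after summer, adding “Doubling partner speeds over-reaction and lowers target”. My number stands above the forecast's, and both rest on the same readings, so their closeness is no check.

    catalyst intermediate C → free catalyst + target (k = 0.0110 s⁻¹)
    coupling partner + target → over-reaction product (k = 1.30 × 10⁻⁴ L mol⁻¹ s⁻¹)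
    solid substrate ⇌ starting material, rate k3*(cs3 - [starting material]) while solid is left; crystals form when [starting material] > cs3 (solubility = 12.0 mM, k = 2.10 × 10⁻⁶ s⁻¹)
    catalyst intermediate A ⇌ catalyst intermediate B (K = 0.400, k = 0.00120 s⁻¹)
    coupling partner + free catalyst → catalyst intermediate A (k = 0.00460 L mol⁻¹ s⁻¹)
    starting material + catalyst intermediate B → catalyst intermediate C (k = 0.160 L mol⁻¹ s⁻¹)

The flask gives 9.39 %, with spring the best change at 6.6 percentage points and 14.0 % after summer. At 6.00 d this flask holds 28.1 % of over-reaction product, more than its 9.39 % of target. Dividing the flask's target by the holding time reads its feed, as a fraction of the charge, at 0.0745 d⁻¹. With 16.0 equiv of coupling partner, the holding time shortens in proportion to 0.315 d, and that neighbouring flask, at 2.47 % of target, reads a feed of 0.0784 d⁻¹.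

(The numbers in the tables were generated by integration from invented constants.)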